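**Plan**

- Retrosynthesis: the two CH2OH groups on C3 and C4 are traced back to N-acyl oxazolidinone carbonyls. The ring is then cut at O1–C2 and O1–C5 (removing one water) and at C3–C4, which leaves two identical sinapoyl imides.
- Enabling feature: the target is the C2-symmetric C3–C4 (β–β) dimer of two 4-hydroxy-3,5-dimethoxyphenylpropanoid halves. Their benzylic carbons C2 and C5 share the ring oxygen O1 of the single tetrahydrofuran ring, and each half carries a free para-phenol that can be oxidised by one electron.
- Forward: sinapic acid is O-silylated, joined to 4-benzyl-2-oxazolidinone and desilylated. FeCl3 in aqueous acetone then forms C3–C4, and water closes the only ring (O1–C2, O1–C5). LiBH4 finally converts both imides into the hydroxymethyl groups.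
- Stereochemistry: C3 and C4 come from the auxiliary-biased like coupling, made stereochemically pure by separating diastereomers. C2 and C5 come from reversible, acid-mediated benzylic C–O formation that places each aryl group trans to its neighbour. The reduction touches no stereocentre.

Key step: step 4

Assumption: in aqueous acetone the imide is taken to be unchelated by trivalent iron and to react as its dipole-minimised (carbonyls anti), s-cis rotamer. The auxiliary must leave open the face of the α-carbon that leads to the required (3R,4R)-diimide; a chelated rotamer would reverse which face is open, so the enantiomer to use is assigned by a test reaction, with the same operations in either case.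

**Route**

Step 1
Reactants: 1 sinapic acid
Product: 3 (2E)-3-{4-[tert-butyl(dimethyl)silyloxy]-3,5-dimethoxyphenyl}prop-2-enoic acid, via bis-silylated sinapic acid 2 (not isolated)
Conditions: TBSCl (2.4 equiv), imidazole, DMF, rt; then AcOH/THF/H2O, rt
Reagents that add atoms: tert-butyldimethylsilyl chloride, CC(C)(C)[Si](C)(C)Cl
Why: Silylation of both acidic OH groups with a silyl chloride and imidazole, followed by selective hydrolysis of the far more labile silyl ester, should leave the phenol masked as its silyl ether; no stereocentre is formed and the E-alkene is untouched.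

Step 2
Reactants: 3 (2E)-3-{4-[tert-butyl(dimethyl)silyloxy]-3,5-dimethoxyphenyl}prop-2-enoic acid; 4 4-benzyl-2-oxazolidinone (enantiomer that leads to 10)
Product: 6 4-benzyl-3-[(2E)-3-{4-[tert-butyl(dimethyl)silyloxy]-3,5-dimethoxyphenyl}prop-2-enoyl]-1,3-oxazolidin-2-one, via mixed pivalic anhydride 5 (not isolated)
Conditions: PivCl, Et3N, THF, −20 °C; then LiCl, 4, −20 °C → rt
Reagents that add atoms: pivaloyl chloride, CC(C)(C)C(=O)Cl (its atoms are carried only by intermediate 5)
Why: N-Acylation of an oxazolidinone through a mixed pivalic anhydride under LiCl/Et3N activation is the standard entry to enoyl imides; the hindered pivaloyl carbonyl directs attack to the sinapoyl carbonyl and the auxiliary stereocentre is carried in unchanged.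

Step 3
Reactants: 6 4-benzyl-3-[(2E)-3-{4-[tert-butyl(dimethyl)silyloxy]-3,5-dimethoxyphenyl}prop-2-enoyl]-1,3-oxazolidin-2-one
Product: 7 4-benzyl-3-[(2E)-3-(4-hydroxy-3,5-dimethoxyphenyl)prop-2-enoyl]-1,3-oxazolidin-2-one
Conditions: TBAF, AcOH, THF, 0 °C
Reagents that add atoms: none
Why: Fluoride-induced desilylation of an aryl silyl ether, buffered with acetic acid so that neither fluoride nor free phenoxide attacks the imide, should release the phenol needed for oxidation.

Step 4
Reactants: 7 4-benzyl-3-[(2E)-3-(4-hydroxy-3,5-dimethoxyphenyl)prop-2-enoyl]-1,3-oxazolidin-2-one (two molecules)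
Product: 10 3,3'-[(2R,3R,4R,5R)-2,5-bis(4-hydroxy-3,5-dimethoxyphenyl)oxolane-3,4-dicarbonyl]bis(4-benzyl-1,3-oxazolidin-2-one), via bis(quinone methide) diimide 8 (not isolated), via hydroxy quinone methide 9 (not isolated)
Conditions: FeCl3·6H2O (1.1 equiv per phenol), acetone/H2O 2:1, argon, 0 °C → rt, stirred on in the HCl-acidic medium to equilibrate C2/C5; diastereomers separated on silica or by crystallisation
Reagents that add atoms: water, O
Why: Proposed new method: FeCl3 (trivalent iron) should oxidise each phenol of 7 by one electron to a phenoxyl radical delocalised onto the carbon α to the imide carbonyl; two such radicals combine there (the future C3–C4) to give bis(quinone methide) 8, water adds 1,6 to one methide carbon to give 9, and the new benzylic hydroxyl closes onto the second methide carbon in a 5-exo-trig oxa-conjugate addition (O1–C2 and O1–C5), forming the only ring. The closest known reaction types are the FeCl3/aqueous acetone β–β dehydrodimerisation of sinapate and ferulate esters with water capture to 2,5-diaryltetrahydrofuran-3,4-dicarboxylates and the auxiliary-directed oxidative homocoupling of imide enolates; what is new is steering the phenoxyl coupling with an oxazolidinone. C3 and C4 are set in the C–C coupling by the auxiliary: in the carbonyl-anti, s-cis rotamer the benzyl group on C4 of each oxazolidinone lies over one face of the α-carbon, both radicals should bond through the open face, and with the appropriate enantiomer this like pairing gives the (3R,4R) arrangement; the two like dimers and the unlike dimer are diastereomers, so whatever the kinetic bias does not secure can be removed by separation. C2 and C5 are set under thermodynamic control: the HCl set free keeps water addition and ring closure reversible through the 4-hydroxy-3,5-dimethoxybenzyl cation or quinone methide, so each aryl group should settle trans to its neighbouring acyl group (2R,5R, all-trans). The step needs coupling at the side chain only and hydration faster than side reactions: the 3- and 5-methoxy groups block ring coupling, the weakly nucleophilic imide carbonyl cannot lactonise onto the methides as a carboxylic acid would, and the high water content should let hydration outrun tautomerisation of 8 to arylidene imides and Friedel–Crafts closure to an aryldihydronaphthalene.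

Step 5
Reactants: 10 3,3'-[(2R,3R,4R,5R)-2,5-bis(4-hydroxy-3,5-dimethoxyphenyl)oxolane-3,4-dicarbonyl]bis(4-benzyl-1,3-oxazolidin-2-one)
Product: 11 [(2R,3S,4S,5R)-2,5-bis(4-hydroxy-3,5-dimethoxyphenyl)oxolane-3,4-diyl]dimethanol
Conditions: LiBH4 (excess), THF/MeOH, 0 °C → rt; aq NH4Cl
Reagents that add atoms: none
Why: Reductive cleavage of N-acyl oxazolidinones with LiBH4 should deliver both primary alcohols and free the auxiliary without touching the benzylic ethers or any stereocentre; the descriptors at C3 and C4 change from R to S only because CH2OH ranks below C2 and C5 whereas the acyl carbon ranks above them.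

**Compound list**

1 | sinapic acid, (2E)-3-(4-hydroxy-3,5-dimethoxyphenyl)prop-2-enoic acid | COc1cc(/C=C/C(=O)O)cc(OC)c1O | starting material
2 | tert-butyldimethylsilyl (2E)-3-{4-[tert-butyl(dimethyl)silyloxy]-3,5-dimethoxyphenyl}prop-2-enoate (not isolated) | COc1cc(/C=C/C(=O)O[Si](C)(C)C(C)(C)C)cc(OC)c1O[Si](C)(C)C(C)(C)C | intermediate
3 | (2E)-3-{4-[tert-butyl(dimethyl)silyloxy]-3,5-dimethoxyphenyl}prop-2-enoic acid | COc1cc(/C=C/C(=O)O)cc(OC)c1O[Si](C)(C)C(C)(C)C | intermediate
4 | 4-benzyl-2-oxazolidinone (one enantiomer, drawn without its configuration throughout) | O=C1NC(Cc2ccccc2)CO1 | starting material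
5 | mixed anhydride of 3 with pivalic acid (not isolated) | COc1cc(/C=C/C(=O)OC(=O)C(C)(C)C)cc(OC)c1O[Si](C)(C)C(C)(C)C | intermediate
6 | 4-benzyl-3-[(2E)-3-{4-[tert-butyl(dimethyl)silyloxy]-3,5-dimethoxyphenyl}prop-2-enoyl]-1,3-oxazolidin-2-one | COc1cc(/C=C/C(=O)N2C(Cc3ccccc3)COC2=O)cc(OC)c1O[Si](C)(C)C(C)(C)C | intermediate
7 | 4-benzyl-3-[(2E)-3-(4-hydroxy-3,5-dimethoxyphenyl)prop-2-enoyl]-1,3-oxazolidin-2-one (key-step precursor) | COc1cc(/C=C/C(=O)N2C(Cc3ccccc3)COC2=O)cc(OC)c1O | intermediate
8 | 3,3'-{(2S,3S)-2,3-bis[(3,5-dimethoxy-4-oxocyclohexa-2,5-dien-1-ylidene)methyl]butanedioyl}bis(4-benzyl-1,3-oxazolidin-2-one) (not isolated) | COC1=CC(=C[C@H](C(=O)N2C(Cc3ccccc3)COC2=O)[C@H](C=C2C=C(OC)C(=O)C(OC)=C2)C(=O)N2C(Cc3ccccc3)COC2=O)C=C(OC)C1=O | intermediate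
9 | 3,3'-{(2R,3S)-2-[(R)-hydroxy(4-hydroxy-3,5-dimethoxyphenyl)methyl]-3-[(3,5-dimethoxy-4-oxocyclohexa-2,5-dien-1-ylidene)methyl]butanedioyl}bis(4-benzyl-1,3-oxazolidin-2-one), the epimer that closes to 10 (not isolated) | COc1cc([C@H](O)[C@H](C(=O)N2C(Cc3ccccc3)COC2=O)[C@H](C=C2C=C(OC)C(=O)C(OC)=C2)C(=O)N2C(Cc3ccccc3)COC2=O)cc(OC)c1O | intermediate
10 | 3,3'-[(2R,3R,4R,5R)-2,5-bis(4-hydroxy-3,5-dimethoxyphenyl)oxolane-3,4-dicarbonyl]bis(4-benzyl-1,3-oxazolidin-2-one), all-trans (key-step product) | COc1cc([C@@H]2O[C@@H](c3cc(OC)c(O)c(OC)c3)[C@H](C(=O)N3C(Cc4ccccc4)COC3=O)[C@H]2C(=O)N2C(Cc3ccccc3)COC2=O)cc(OC)c1O | intermediate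
11 | [(2R,3S,4S,5R)-2,5-bis(4-hydroxy-3,5-dimethoxyphenyl)oxolane-3,4-diyl]dimethanol, all-trans | COc1cc([C@@H]2O[C@@H](c3cc(OC)c(O)c(OC)c3)[C@H](CO)[C@H]2CO)cc(OC)c1O | target

**Step count and risks**

Total step count: 5. Longest linear sequence: 5 steps (1 → 3 → 6 → 7 → 10 → 11).

Steps most likely to fail:

1. Step 4 (the step carrying the label). What may go wrong:
   - poor facial discrimination in the radical–radical coupling, so that all three C3/C4 diastereomers form in similar amounts;
   - tautomerisation of the bis(quinone methide) to arylidene imides and Friedel–Crafts closure to an aryldihydronaphthalene before water is captured;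
   - incomplete convergence of the C2/C5 epimers, or over-oxidation of the product phenols.

   Fallback with known chemistry, setting out from 1 and returning to the route at 11. Fischer esterification of 1 (EtOH, catalytic H2SO4, reflux) gives ethyl (E)-sinapate F1. Its dehydrodimerisation with FeCl3·6H2O in aqueous acetone, the established β–β coupling of sinapate esters with water capture, followed by brief acid equilibration of the benzylic centres, gives racemic all-trans diethyl 2,5-bis(4-hydroxy-3,5-dimethoxyphenyl)oxolane-3,4-dicarboxylate F2. LiAlH4 in THF reduces F2 to the racemic all-trans diol F3. Preparative HPLC on an amylose tris(3,5-dimethylphenylcarbamate) phase separates the enantiomers, and the (2R,3S,4S,5R) antipode is 11.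

2. Step 5. What may go wrong:
   - hydride attack at the ring carbonyl of the crowded oxazolidinones, giving ring-opened hydroxyethyl amides instead of the alcohols;
   - base-induced epimerisation at C3/C4, or retro-oxa-Michael opening of the tetrahydrofuran in the phenoxide/alkoxide medium.

   Fallback setting out from 10 and returning at 11. LiOH/H2O2 (THF/H2O, 0 °C), which attacks only the exocyclic carbonyl even of hindered imides, cleaves both auxiliaries to (2R,3R,4R,5R)-2,5-bis(4-hydroxy-3,5-dimethoxyphenyl)oxolane-3,4-dicarboxylic acid F4 with recovery of 4. BH3·THF (0 °C → rt) then reduces both carboxylic acids to the primary alcohols and gives 11 without a strongly basic medium.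

3. Step 3. What may go wrong:
   - sluggish cleavage of the doubly ortho-substituted aryl silyl ether under buffered fluoride;
   - opening of the imide by fluoride or phenoxide once the buffer is reduced.

   Fallback setting out from 4 and returning at 7, without any phenol protecting group. N-Acylation of 4 with bromoacetyl bromide (n-BuLi, THF, −78 °C) gives 4-benzyl-3-(bromoacetyl)oxazolidin-2-one F5. PPh3 in toluene converts F5 into the phosphonium bromide F6, and aqueous NaOH deprotonates this to the stabilised ylide 4-benzyl-3-[(triphenylphosphoranylidene)acetyl]oxazolidin-2-one F7. Heating F7 with commercial syringaldehyde (4-hydroxy-3,5-dimethoxybenzaldehyde) in toluene gives 7 by an E-selective Wittig reaction; stabilised ylides are known to olefinate unprotected 4-hydroxybenzaldehydes.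

**Further compounds**

F1 | step 4 | ethyl (2E)-3-(4-hydroxy-3,5-dimethoxyphenyl)prop-2-enoate | COc1cc(/C=C/C(=O)OCC)cc(OC)c1O
F2 | step 4 | racemic diethyl (2R*,3R*,4R*,5R*)-2,5-bis(4-hydroxy-3,5-dimethoxyphenyl)oxolane-3,4-dicarboxylate (both enantiomers written) | COc1cc([C@@H]2O[C@@H](c3cc(OC)c(O)c(OC)c3)[C@H](C(=O)OCC)[C@H]2C(=O)OCC)cc(OC)c1O.COc1cc([C@H]2O[C@H](c3cc(OC)c(O)c(OC)c3)[C@@H](C(=O)OCC)[C@@H]2C(=O)OCC)cc(OC)c1O
F3 | step 4 | racemic [(2R*,3S*,4S*,5R*)-2,5-bis(4-hydroxy-3,5-dimethoxyphenyl)oxolane-3,4-diyl]dimethanol (both enantiomers written) | COc1cc([C@@H]2O[C@@H](c3cc(OC)c(O)c(OC)c3)[C@H](CO)[C@H]2CO)cc(OC)c1O.COc1cc([C@H]2O[C@H](c3cc(OC)c(O)c(OC)c3)[C@@H](CO)[C@@H]2CO)cc(OC)c1O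
F4 | step 5 | (2R,3R,4R,5R)-2,5-bis(4-hydroxy-3,5-dimethoxyphenyl)oxolane-3,4-dicarboxylic acid | COc1cc([C@@H]2O[C@@H](c3cc(OC)c(O)c(OC)c3)[C@H](C(=O)O)[C@H]2C(=O)O)cc(OC)c1O
F5 | step 3 | 4-benzyl-3-(bromoacetyl)oxazolidin-2-one | O=C(CBr)N1C(Cc2ccccc2)COC1=O
F6 | step 3 | [2-(4-benzyl-2-oxo-1,3-oxazolidin-3-yl)-2-oxoethyl]triphenylphosphonium bromide | [Br-].O=C(C[P+](c1ccccc1)(c1ccccc1)c1ccccc1)N1C(Cc2ccccc2)COC1=O
F7 | step 3 | 4-benzyl-3-[(triphenylphosphoranylidene)acetyl]oxazolidin-2-one | O=C(C=P(c1ccccc1)(c1ccccc1)c1ccccc1)N1C(Cc2ccccc2)COC1=O
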